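Side chain numbered C1' (benzylic CH2) to C15'; the target is 5'R, 11'R, 2'E, 6'E.
Feature used: across the E C6'=C7' alkene the C7' methyl is cis to C5', so the C5' oxygen, C5', C6', C7' and the methyl carbon can be held as a five-membered butenolide ring whose carbonyl carbon is the future methyl.
Cuts, in retrosynthetic order: C12' ketone to its dithiane; C7'–CH3 back to the lactone carbonyl; C6'=C7' (ring-closing metathesis); the ester C–O at the C5' oxygen; then C7'–C8', C12'–C13' and C10'–C11' in the acid, and C1'–C2', C3'–CH3 and C3'–C4' in the alcohol.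
Forward: phenol 1 gives benzylic chloride 5; (R)-epichlorohydrin gives enynol 12, which is joined to 5 as alcohol 14; the Evans imide gives acid 26; 14 and 26 are esterified, the only ring of the route (the butenolide) closes, and it is then opened and reduced to the C7' methyl before ketone and phenol are unmasked.
Stereochemistry: C5' comes from (R)-epichlorohydrin and is never a reacting centre; C11' from an Evans alkylation; C2'=C3' (E) from syn-carboalumination and retentive coupling; C6'=C7' (E) from the cis alkene imposed by the five-membered ring.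

Key step: step 17

Step 1
Reactants: 1 4-methoxy-2-methylphenol
Product: 2 2-hydroxy-5-methoxy-3-methylbenzaldehyde
Conditions: MgCl2, Et3N, (CH2O)n, MeCN, reflux; aq. HCl work-up
Reagents that add atoms: paraformaldehyde (as formaldehyde), C=O
Why: Magnesium phenoxide-directed ortho-formylation (Casnati–Skattebøl reaction) delivers formaldehyde to the only free position ortho to the hydroxyl, the other ortho position carrying the methyl group and the para position the methoxy group.

Step 2
Reactants: 2 2-hydroxy-5-methoxy-3-methylbenzaldehyde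
Product: 3 2-(tert-butyldimethylsilyloxy)-5-methoxy-3-methylbenzaldehyde
Conditions: t-BuMe2SiCl, imidazole, DMF, rt
Reagents that add atoms: tert-butyldimethylsilyl chloride, CC(C)(C)[Si](C)(C)Cl
Why: Imidazole-promoted silylation of a phenol gives an aryl silyl ether that tolerates the organoaluminium, hydride and ruthenium chemistry ahead and is removed by fluoride at the end.

Step 3
Reactants: 3 2-(tert-butyldimethylsilyloxy)-5-methoxy-3-methylbenzaldehyde
Product: 4 [2-(tert-butyldimethylsilyloxy)-5-methoxy-3-methylphenyl]methanol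
Conditions: NaBH4, MeOH/THF, 0 °C, short reaction time; aq. NH4Cl
Reagents that add atoms: none
Why: Borohydride reduction of an aryl aldehyde is fast at 0 °C, and a cold, prompt quench should suppress migration of silicon from the phenolic to the benzylic oxygen.

Step 4
Reactants: 4 [2-(tert-butyldimethylsilyloxy)-5-methoxy-3-methylphenyl]methanol
Product: 5 tert-butyl[2-(chloromethyl)-4-methoxy-6-methylphenoxy]dimethylsilane
Conditions: MsCl, Et3N, LiCl, THF, 0 °C → rt
Reagents that add atoms: lithium chloride, [Li+].[Cl-]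
Why: Mesylation of the benzylic alcohol and in situ SN2 displacement by chloride gives a benzylic chloride that can be stored yet adds oxidatively to zerovalent palladium.

Step 5
Reactants: 6 ethynyltrimethylsilane; 7 (R)-epichlorohydrin
Product: 9 (2R)-1-chloro-5-(trimethylsilyl)pent-4-yn-2-ol, via lithium (trimethylsilyl)acetylide 8 (not isolated)
Conditions: n-BuLi, THF, −78 °C; BF3·OEt2; then 7, −78 °C
Reagents that add atoms: none
Why: BF3-promoted alkynylation of an epoxide (Yamaguchi-type opening) occurs at the unsubstituted ring carbon, the future C4', so the stereocentre of 7 (the future C5') is not touched and the chloromethyl group is kept for the next step.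

Step 6
Reactants: 9 (2R)-1-chloro-5-(trimethylsilyl)pent-4-yn-2-ol
Product: 11 (3R)-6-(trimethylsilyl)hex-1-en-5-yn-3-ol, via (2R)-2-[3-(trimethylsilyl)prop-2-yn-1-yl]oxirane 10 (not isolated)
Conditions: Me3SI (slight excess over base), n-BuLi, THF, −20 °C; then 9, −20 °C → rt
Reagents that add atoms: trimethylsulfonium iodide, C[S+](C)C.[I-]
Why: Base closes the chlorohydrin to the terminal epoxide, and excess dimethylsulfonium methylide (the Corey–Chaykovsky reagent) opens it at CH2 and then loses dimethyl sulfide by elimination, a one-carbon homologation of an epoxide to a vinyl carbinol in which no bond to the stereocentre is broken.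

Step 7
Reactants: 11 (3R)-6-(trimethylsilyl)hex-1-en-5-yn-3-ol
Product: 12 (3R)-hex-1-en-5-yn-3-ol
Conditions: K2CO3 (cat.), MeOH, rt; careful concentration (volatile)
Reagents that add atoms: none
Why: Methanolysis of the alkynyl C–Si bond under catalytic carbonate is selective and leaves the allylic alcohol untouched.

Step 8
Reactants: 12 (3R)-hex-1-en-5-yn-3-ol; 5 tert-butyl[2-(chloromethyl)-4-methoxy-6-methylphenoxy]dimethylsilane
Product: 14 (3R,5E)-7-[2-(tert-butyldimethylsilyloxy)-5-methoxy-3-methylphenyl]-5-methylhepta-1,5-dien-3-ol, via (E)-alkenylalane 13 (not isolated)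
Conditions: Me3Al (3 equiv), Cp2ZrCl2 (0.3 equiv), CH2Cl2, 0 °C → rt; then 5, Pd(PPh3)4 (5 mol %), THF, rt
Reagents that add atoms: trimethylaluminium, C[Al](C)C
Why: Zirconium-catalysed Negishi carboalumination adds methyl and aluminium syn across the terminal alkyne with methyl on the internal carbon (C3'), and the palladium-catalysed Negishi coupling of the alkenylalane with benzylic chloride 5 proceeds with retention, which fixes the E geometry of C2'=C3' while the terminal alkene reacts far more slowly.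

Step 9
Reactants: 15 (4S)-4-benzyl-3-propanoyl-1,3-oxazolidin-2-one
Product: 17 (4S)-4-benzyl-3-[(2R)-2-methylpent-4-enoyl]-1,3-oxazolidin-2-one, via sodium (Z)-enolate 16 (not isolated)
Conditions: NaN(SiMe3)2, THF, −78 °C; allyl iodide, −78 → −40 °C
Reagents that add atoms: allyl iodide, C=CCI
Why: Evans asymmetric alkylation: the chelated (Z)-enolate is attacked by allyl iodide on the face opposite the benzyl group of the auxiliary, which sets the R configuration of the future C11'.

Step 10
Reactants: 17 (4S)-4-benzyl-3-[(2R)-2-methylpent-4-enoyl]-1,3-oxazolidin-2-one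
Product: 18 (2R)-2-methylpent-4-en-1-ol
Conditions: LiBH4, H2O (1 equiv), Et2O, 0 °C; aq. NaOH work-up
Reagents that add atoms: none
Why: Reductive cleavage of the imide by LiBH4 at the exocyclic carbonyl releases the auxiliary and gives the primary alcohol without epimerisation.

Step 11
Reactants: 18 (2R)-2-methylpent-4-en-1-ol
Product: 19 (2R)-2-methylpent-4-enal
Conditions: (COCl)2, DMSO, CH2Cl2, −78 °C; i-Pr2NEt, −78 → −20 °C; kept as a cold CH2Cl2 solution
Reagents that add atoms: none
Why: Swern oxidation at low temperature with a hindered amine base should give the α-branched aldehyde with minimal enolisation, and the volatile product is carried on in solution.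

Step 12
Reactants: 19 (2R)-2-methylpent-4-enal
Product: 20 2-[(2R)-pent-4-en-2-yl]-1,3-dithiane
Conditions: HS(CH2)3SH, BF3·OEt2 (cat.), CH2Cl2, −20 → 0 °C
Reagents that add atoms: propane-1,3-dithiol, SCCCS
Why: Lewis acid-catalysed thioacetalisation gives the 1,3-dithiane, which is both the acyl anion equivalent for the next step and the mask for the C12' ketone.

Step 13
Reactants: 20 2-[(2R)-pent-4-en-2-yl]-1,3-dithiane
Product: 22 2-(3-methylbut-2-en-1-yl)-2-[(2R)-pent-4-en-2-yl]-1,3-dithiane, via 2-lithio-1,3-dithiane 21 (not isolated)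
Conditions: t-BuLi, THF/HMPA (9:1), −78 °C; prenyl bromide, −78 → 0 °C
Reagents that add atoms: prenyl bromide (1-bromo-3-methylbut-2-ene), CC(C)=CCBr
Why: Corey–Seebach alkylation: the lithiated dithiane attacks the primary allylic bromide at its CH2 terminus (SN2), forming C12'–C13' and placing the β,γ-alkene without ever exposing a free, isomerisable ketone.

Step 14
Reactants: 22 2-(3-methylbut-2-en-1-yl)-2-[(2R)-pent-4-en-2-yl]-1,3-dithiane; 23 methyl 2-bromoacrylate
Product: 25 methyl (6R)-2-methylidene-6-[2-(3-methylbut-2-en-1-yl)-1,3-dithian-2-yl]heptanoate, via B-alkyl-9-borabicyclo[3.3.1]nonane 24 (not isolated)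
Conditions: 9-BBN, THF, 0 °C → rt; then 23, PdCl2(dppf) (5 mol %), AsPh3, Cs2CO3, DMF/H2O, rt
Reagents that add atoms: none
Why: 9-BBN hydroborates the monosubstituted alkene at its terminus in preference to the trisubstituted one, and B-alkyl Suzuki–Miyaura coupling with the alkenyl bromide forms C7'–C8' under mild base at room temperature.

Step 15
Reactants: 25 methyl (6R)-2-methylidene-6-[2-(3-methylbut-2-en-1-yl)-1,3-dithian-2-yl]heptanoate
Product: 26 (6R)-2-methylidene-6-[2-(3-methylbut-2-en-1-yl)-1,3-dithian-2-yl]heptanoic acid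
Conditions: LiOH, THF/H2O, rt; then 1 M HCl to pH 3
Reagents that add atoms: lithium hydroxide, [Li+].[OH-]
Why: Saponification of the methyl ester is safe here because no stereocentre is α to a carbonyl group and the dithiane is inert to hydroxide and to brief acidification.

Step 16
Reactants: 14 (3R,5E)-7-[2-(tert-butyldimethylsilyloxy)-5-methoxy-3-methylphenyl]-5-methylhepta-1,5-dien-3-ol; 26 (6R)-2-methylidene-6-[2-(3-methylbut-2-en-1-yl)-1,3-dithian-2-yl]heptanoic acid
Product: 27 (3R,5E)-7-[2-(tert-butyldimethylsilyloxy)-5-methoxy-3-methylphenyl]-5-methylhepta-1,5-dien-3-yl (6R)-2-methylidene-6-[2-(3-methylbut-2-en-1-yl)-1,3-dithian-2-yl]heptanoate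
Conditions: DCC, DMAP (cat.), CH2Cl2, 0 °C → rt
Reagents that add atoms: none
Why: Steglich esterification acylates the secondary allylic alcohol with retention at C5', since the C5'–O bond is not broken.

Step 17
Reactants: 27 (3R,5E)-7-[2-(tert-butyldimethylsilyloxy)-5-methoxy-3-methylphenyl]-5-methylhepta-1,5-dien-3-yl (6R)-2-methylidene-6-[2-(3-methylbut-2-en-1-yl)-1,3-dithian-2-yl]heptanoate
Product: 28 (5R)-5-{(2E)-4-[2-(tert-butyldimethylsilyloxy)-5-methoxy-3-methylphenyl]-2-methylbut-2-en-1-yl}-3-{(4R)-4-[2-(3-methylbut-2-en-1-yl)-1,3-dithian-2-yl]pentyl}furan-2(5H)-one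
Conditions: second-generation Grubbs catalyst (H2IMes)(PCy3)Cl2Ru=CHPh (10 mol %, two portions), toluene (0.005 M), 80 °C, argon sparge
Reagents that add atoms: none
Why: The ruthenium alkylidene first exchanges with the monosubstituted C6' vinyl group, the new alkylidene adds to the 1,1-disubstituted acrylate alkene in a [2+2] cycloaddition, and cycloreversion of the ruthenacyclobutane forms C6'=C7' with loss of ethylene. The closest known reaction type is the ring-closing metathesis of allyl 2-alkylacrylates to 3-substituted furan-2(5H)-ones with N-heterocyclic carbene ruthenium catalysts. The single ring closes as a five-membered unsaturated lactone by intramolecular alkene metathesis, the new double bond being endocyclic. No stereocentre is formed; the ring can only hold a cis double bond, so C5' and the carbonyl carbon (the future C7' methyl) end up cis, and C5' and C11' are not involved. The step needs site selectivity among five alkenes, which the substrate provides because only the vinyl and acrylate alkenes are unhindered and able to form a small ring, whereas the two trisubstituted alkenes react slowly and could only give strained or medium rings; high dilution disfavours dimerisation and the raised catalyst loading offsets coordination by the dithiane sulfur atoms.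

Step 18
Reactants: 28 (5R)-5-{(2E)-4-[2-(tert-butyldimethylsilyloxy)-5-methoxy-3-methylphenyl]-2-methylbut-2-en-1-yl}-3-{(4R)-4-[2-(3-methylbut-2-en-1-yl)-1,3-dithian-2-yl]pentyl}furan-2(5H)-one
Product: 29 (2Z,4R,6E)-8-[2-(tert-butyldimethylsilyloxy)-5-methoxy-3-methylphenyl]-6-methyl-2-{(4R)-4-[2-(3-methylbut-2-en-1-yl)-1,3-dithian-2-yl]pentyl}octa-2,6-diene-1,4-diol
Conditions: i-Bu2AlH (4 equiv), CH2Cl2, −78 → 0 °C; aq. KNaC4H4O6 (potassium sodium tartrate)
Reagents that add atoms: none
Why: i-Bu2AlH reduces the lactone through the lactol to the ene-1,4-diol by 1,2-reduction only, which carries the ring-imposed alkene geometry into the open chain.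

Step 19
Reactants: 29 (2Z,4R,6E)-8-[2-(tert-butyldimethylsilyloxy)-5-methoxy-3-methylphenyl]-6-methyl-2-{(4R)-4-[2-(3-methylbut-2-en-1-yl)-1,3-dithian-2-yl]pentyl}octa-2,6-diene-1,4-diol
Product: 31 {[(2Z,4R,6E)-8-[2-(tert-butyldimethylsilyloxy)-5-methoxy-3-methylphenyl]-1-chloro-6-methyl-2-{(4R)-4-[2-(3-methylbut-2-en-1-yl)-1,3-dithian-2-yl]pentyl}octa-2,6-dien-4-yl]oxy}triethylsilane, via hydroxy allylic chloride 30 (not isolated)
Conditions: MsCl (1.1 equiv), 2,4,6-collidine, LiCl, DMF, −10 → 0 °C; then imidazole, Et3SiCl, 0 °C → rt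
Reagents that add atoms: lithium chloride, [Li+].[Cl-]; chlorotriethylsilane, CC[Si](Cl)(CC)CC
Why: Mesylation occurs at the less hindered primary allylic hydroxyl and chloride displaces the mesylate by SN2, while silylation of the C5' hydroxyl in the same flask prevents its cyclisation onto the allylic chloride to a 2,5-dihydrofuran and its directing of hydride in the next step.

Step 20
Reactants: 31 {[(2Z,4R,6E)-8-[2-(tert-butyldimethylsilyloxy)-5-methoxy-3-methylphenyl]-1-chloro-6-methyl-2-{(4R)-4-[2-(3-methylbut-2-en-1-yl)-1,3-dithian-2-yl]pentyl}octa-2,6-dien-4-yl]oxy}triethylsilane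
Product: 32 tert-butyl(4-methoxy-2-methyl-6-{(2E,5R,6E,11R)-3,7-dimethyl-11-[2-(3-methylbut-2-en-1-yl)-1,3-dithian-2-yl]-5-(triethylsilyloxy)dodeca-2,6-dien-1-yl}phenoxy)dimethylsilane
Conditions: LiBHEt3, THF, −78 → 0 °C
Reagents that add atoms: none
Why: LiBHEt3 displaces the primary allylic chloride by direct SN2 attack of hydride, the γ-carbon being shielded by the neighbouring silyloxy-bearing centre, and so turns the former lactone carbonyl carbon into the C7' methyl of the E alkene.

Step 21
Reactants: 32 tert-butyl(4-methoxy-2-methyl-6-{(2E,5R,6E,11R)-3,7-dimethyl-11-[2-(3-methylbut-2-en-1-yl)-1,3-dithian-2-yl]-5-(triethylsilyloxy)dodeca-2,6-dien-1-yl}phenoxy)dimethylsilane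
Product: 33 (6R,10E,12R,14E)-16-[2-(tert-butyldimethylsilyloxy)-5-methoxy-3-methylphenyl]-2,6,10,14-tetramethyl-12-(triethylsilyloxy)hexadeca-2,10,14-trien-5-one
Conditions: MeI (excess), CaCO3, MeCN/H2O (9:1), 45 °C
Reagents that add atoms: water, O
Why: Alkylative hydrolysis of the dithiane (S-methylation, then attack of water) under carbonate buffering frees the C12' ketone near neutrality, so the β,γ-alkene should not move into conjugation and C11' should not epimerise.

Step 22
Reactants: 33 (6R,10E,12R,14E)-16-[2-(tert-butyldimethylsilyloxy)-5-methoxy-3-methylphenyl]-2,6,10,14-tetramethyl-12-(triethylsilyloxy)hexadeca-2,10,14-trien-5-one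
Product: 34 (6R,10E,12R,14E)-12-hydroxy-16-(2-hydroxy-5-methoxy-3-methylphenyl)-2,6,10,14-tetramethylhexadeca-2,10,14-trien-5-one
Conditions: Bu4NF, AcOH (1:1), THF, 0 °C → rt
Reagents that add atoms: none
Why: Fluoride buffered with acetic acid cleaves both the aryl and the secondary alkyl silyl ether, and the buffer keeps the medium non-basic towards the β,γ-unsaturated ketone.

Compound list
1 | 4-methoxy-2-methylphenol | COc1ccc(O)c(C)c1 | starting material
2 | 2-hydroxy-5-methoxy-3-methylbenzaldehyde | COc1cc(C)c(O)c(C=O)c1 | intermediate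
3 | 2-(tert-butyldimethylsilyloxy)-5-methoxy-3-methylbenzaldehyde | COc1cc(C)c(O[Si](C)(C)C(C)(C)C)c(C=O)c1 | intermediate
4 | [2-(tert-butyldimethylsilyloxy)-5-methoxy-3-methylphenyl]methanol | COc1cc(C)c(O[Si](C)(C)C(C)(C)C)c(CO)c1 | intermediate
5 | tert-butyl[2-(chloromethyl)-4-methoxy-6-methylphenoxy]dimethylsilane | COc1cc(C)c(O[Si](C)(C)C(C)(C)C)c(CCl)c1 | intermediate
6 | ethynyltrimethylsilane | C#C[Si](C)(C)C | starting material
7 | (R)-epichlorohydrin, (2R)-2-(chloromethyl)oxirane | ClC[C@H]1CO1 | starting material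
8 | lithium (trimethylsilyl)acetylide | [Li]C#C[Si](C)(C)C | intermediate
9 | (2R)-1-chloro-5-(trimethylsilyl)pent-4-yn-2-ol | C[Si](C)(C)C#CC[C@@H](O)CCl | intermediate
10 | (2R)-2-[3-(trimethylsilyl)prop-2-yn-1-yl]oxirane | C[Si](C)(C)C#CC[C@@H]1CO1 | intermediate
11 | (3R)-6-(trimethylsilyl)hex-1-en-5-yn-3-ol | C[Si](C)(C)C#CC[C@@H](O)C=C | intermediate
12 | (3R)-hex-1-en-5-yn-3-ol | C#CC[C@@H](O)C=C | intermediate
13 | [(1E,4R)-4-(dimethylalumanyloxy)-2-methylhexa-1,5-dien-1-yl]dimethylalumane | C=C[C@H](O[Al](C)C)C/C(C)=C/[Al](C)C | intermediate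
14 | (3R,5E)-7-[2-(tert-butyldimethylsilyloxy)-5-methoxy-3-methylphenyl]-5-methylhepta-1,5-dien-3-ol | COc1cc(C)c(O[Si](C)(C)C(C)(C)C)c(C/C=C(\C)C[C@@H](O)C=C)c1 | intermediate
15 | (4S)-4-benzyl-3-propanoyl-1,3-oxazolidin-2-one | CCC(=O)N1[C@@H](Cc2ccccc2)COC1=O | starting material
16 | sodium (Z)-enolate of 15 | C/C=C(\O[Na])N1[C@@H](Cc2ccccc2)COC1=O | intermediate
17 | (4S)-4-benzyl-3-[(2R)-2-methylpent-4-enoyl]-1,3-oxazolidin-2-one | C=CC[C@@H](C)C(=O)N1[C@@H](Cc2ccccc2)COC1=O | intermediate
18 | (2R)-2-methylpent-4-en-1-ol | C=CC[C@@H](C)CO | intermediate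
19 | (2R)-2-methylpent-4-enal | C=CC[C@@H](C)C=O | intermediate
20 | 2-[(2R)-pent-4-en-2-yl]-1,3-dithiane | C=CC[C@@H](C)C1SCCCS1 | intermediate
21 | 2-lithio-2-[(2R)-pent-4-en-2-yl]-1,3-dithiane | C=CC[C@@H](C)C1([Li])SCCCS1 | intermediate
22 | 2-(3-methylbut-2-en-1-yl)-2-[(2R)-pent-4-en-2-yl]-1,3-dithiane | C=CC[C@@H](C)C1(CC=C(C)C)SCCCS1 | intermediate
23 | methyl 2-bromoacrylate | COC(=O)C(Br)=C | starting material
24 | 9-{(4R)-4-[2-(3-methylbut-2-en-1-yl)-1,3-dithian-2-yl]pentyl}-9-borabicyclo[3.3.1]nonane | CC(C)=CCC1(SCCCS1)[C@H](C)CCCB1C2CCCC1CCC2 | intermediate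
25 | methyl (6R)-2-methylidene-6-[2-(3-methylbut-2-en-1-yl)-1,3-dithian-2-yl]heptanoate | COC(=O)C(=C)CCC[C@@H](C)C1(CC=C(C)C)SCCCS1 | intermediate
26 | (6R)-2-methylidene-6-[2-(3-methylbut-2-en-1-yl)-1,3-dithian-2-yl]heptanoic acid | OC(=O)C(=C)CCC[C@@H](C)C1(CC=C(C)C)SCCCS1 | intermediate
27 | (3R,5E)-7-[2-(tert-butyldimethylsilyloxy)-5-methoxy-3-methylphenyl]-5-methylhepta-1,5-dien-3-yl (6R)-2-methylidene-6-[2-(3-methylbut-2-en-1-yl)-1,3-dithian-2-yl]heptanoate | COc1cc(C)c(O[Si](C)(C)C(C)(C)C)c(C/C=C(\C)C[C@@H](OC(=O)C(=C)CCC[C@@H](C)C2(CC=C(C)C)SCCCS2)C=C)c1 | intermediate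
28 | (5R)-5-{(2E)-4-[2-(tert-butyldimethylsilyloxy)-5-methoxy-3-methylphenyl]-2-methylbut-2-en-1-yl}-3-{(4R)-4-[2-(3-methylbut-2-en-1-yl)-1,3-dithian-2-yl]pentyl}furan-2(5H)-one | COc1cc(C)c(O[Si](C)(C)C(C)(C)C)c(C/C=C(\C)C[C@H]2OC(=O)C(CCC[C@@H](C)C3(CC=C(C)C)SCCCS3)=C2)c1 | intermediate
29 | (2Z,4R,6E)-8-[2-(tert-butyldimethylsilyloxy)-5-methoxy-3-methylphenyl]-6-methyl-2-{(4R)-4-[2-(3-methylbut-2-en-1-yl)-1,3-dithian-2-yl]pentyl}octa-2,6-diene-1,4-diol | COc1cc(C)c(O[Si](C)(C)C(C)(C)C)c(C/C=C(\C)C[C@@H](O)/C=C(\CO)CCC[C@@H](C)C2(CC=C(C)C)SCCCS2)c1 | intermediate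
30 | (2Z,4R,6E)-8-[2-(tert-butyldimethylsilyloxy)-5-methoxy-3-methylphenyl]-1-chloro-6-methyl-2-{(4R)-4-[2-(3-methylbut-2-en-1-yl)-1,3-dithian-2-yl]pentyl}octa-2,6-dien-4-ol | COc1cc(C)c(O[Si](C)(C)C(C)(C)C)c(C/C=C(\C)C[C@@H](O)/C=C(\CCl)CCC[C@@H](C)C2(CC=C(C)C)SCCCS2)c1 | intermediate
31 | {[(2Z,4R,6E)-8-[2-(tert-butyldimethylsilyloxy)-5-methoxy-3-methylphenyl]-1-chloro-6-methyl-2-{(4R)-4-[2-(3-methylbut-2-en-1-yl)-1,3-dithian-2-yl]pentyl}octa-2,6-dien-4-yl]oxy}triethylsilane | COc1cc(C)c(O[Si](C)(C)C(C)(C)C)c(C/C=C(\C)C[C@@H](O[Si](CC)(CC)CC)/C=C(\CCl)CCC[C@@H](C)C2(CC=C(C)C)SCCCS2)c1 | intermediate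
32 | tert-butyl(4-methoxy-2-methyl-6-{(2E,5R,6E,11R)-3,7-dimethyl-11-[2-(3-methylbut-2-en-1-yl)-1,3-dithian-2-yl]-5-(triethylsilyloxy)dodeca-2,6-dien-1-yl}phenoxy)dimethylsilane | COc1cc(C)c(O[Si](C)(C)C(C)(C)C)c(C/C=C(\C)C[C@@H](O[Si](CC)(CC)CC)/C=C(\C)CCC[C@@H](C)C2(CC=C(C)C)SCCCS2)c1 | intermediate
33 | (6R,10E,12R,14E)-16-[2-(tert-butyldimethylsilyloxy)-5-methoxy-3-methylphenyl]-2,6,10,14-tetramethyl-12-(triethylsilyloxy)hexadeca-2,10,14-trien-5-one | COc1cc(C)c(O[Si](C)(C)C(C)(C)C)c(C/C=C(\C)C[C@@H](O[Si](CC)(CC)CC)/C=C(\C)CCC[C@@H](C)C(=O)CC=C(C)C)c1 | intermediate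
34 | (6R,10E,12R,14E)-12-hydroxy-16-(2-hydroxy-5-methoxy-3-methylphenyl)-2,6,10,14-tetramethylhexadeca-2,10,14-trien-5-one | COc1cc(C)c(O)c(C/C=C(\C)C[C@@H](O)/C=C(\C)CCC[C@@H](C)C(=O)CC=C(C)C)c1 | target

Total step count: 22. Longest linear sequence: 14 steps (steps 9 to 22, from 15).

Steps most likely to fail

Step 17. The catalyst may be tied up by the dithiane sulfur atoms and may engage the 1,1-disubstituted acrylate too slowly, so that dimerisation through the vinyl group competes with ring closure. The fallback forms the ring before the sulfur-bearing chain is attached. It sets out from alcohol 14, which is acylated with acryloyl chloride (Et3N, CH2Cl2, −20 °C) to the acrylate ester F1. Ring-closing metathesis of this sulfur-free diene with the same ruthenium catalyst should give the 3-unsubstituted butenolide F2. α-Iodination (I2, pyridine, CH2Cl2) should give the 3-iodobutenolide F3. B-alkyl Suzuki–Miyaura coupling of F3 with borane 24, made from 22 as in step 14 (PdCl2(dppf), AsPh3, K3PO4, DMF/H2O, rt, mild base to limit deprotonation at C5'), comes back to the route at 28.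

Step 14. The bromoacrylate may polymerise or take up nucleophiles under the basic coupling conditions, and the dithiane may sequester palladium, so that the alkylborane is lost to protodeboronation. The fallback builds the acrylate by olefination instead of cross-coupling. It sets out from 22 through borane 24, which is oxidised (NaBO3·4H2O, THF/H2O) to the primary alcohol F4. F4 is converted (PPh3, I2, imidazole, CH2Cl2) into the primary iodide F5, which alkylates triethyl phosphonoacetate (NaH, DMF, 60 °C) to the phosphonoester F6. Horner–Wadsworth–Emmons reaction of F6 with aqueous formaldehyde (K2CO3, THF) should give the ethyl 2-alkylacrylate F7, and saponification (LiOH, THF/H2O) comes back to the route at 26.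

Step 19. Sulfonylation may also occur at the secondary allylic hydroxyl, and the C5' hydroxyl may cyclise onto the activated primary allylic carbon before it is silylated. The fallback separates the two hydroxyls by protection before any leaving group is made. It sets out from diol 29, which is acylated selectively at the primary hydroxyl (pivaloyl chloride, pyridine, CH2Cl2, −20 °C) to the primary pivalate F8. Silylation (Et3SiOTf, 2,6-lutidine, CH2Cl2, −78 °C) gives the pivalate triethylsilyl ether F9, and i-Bu2AlH (CH2Cl2, −78 °C) removes the pivalate to give the primary allylic alcohol F10. Chlorination of F10 (MsCl, 2,4,6-collidine, LiCl, DMF, 0 °C) comes back to the route at 31.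

Further compounds
F1 | step 17 | (3R,5E)-7-[2-(tert-butyldimethylsilyloxy)-5-methoxy-3-methylphenyl]-5-methylhepta-1,5-dien-3-yl prop-2-enoate | COc1cc(C)c(O[Si](C)(C)C(C)(C)C)c(C/C=C(\C)C[C@@H](OC(=O)C=C)C=C)c1
F2 | step 17 | (5R)-5-{(2E)-4-[2-(tert-butyldimethylsilyloxy)-5-methoxy-3-methylphenyl]-2-methylbut-2-en-1-yl}furan-2(5H)-one | COc1cc(C)c(O[Si](C)(C)C(C)(C)C)c(C/C=C(\C)C[C@H]2OC(=O)C=C2)c1
F3 | step 17 | (5R)-5-{(2E)-4-[2-(tert-butyldimethylsilyloxy)-5-methoxy-3-methylphenyl]-2-methylbut-2-en-1-yl}-3-iodofuran-2(5H)-one | COc1cc(C)c(O[Si](C)(C)C(C)(C)C)c(C/C=C(\C)C[C@H]2OC(=O)C(I)=C2)c1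
F4 | step 14 | (4R)-4-[2-(3-methylbut-2-en-1-yl)-1,3-dithian-2-yl]pentan-1-ol | OCCC[C@@H](C)C1(CC=C(C)C)SCCCS1
F5 | step 14 | 2-[(2R)-5-iodopentan-2-yl]-2-(3-methylbut-2-en-1-yl)-1,3-dithiane | ICCC[C@@H](C)C1(CC=C(C)C)SCCCS1
F6 | step 14 | ethyl (6R)-2-(diethoxyphosphoryl)-6-[2-(3-methylbut-2-en-1-yl)-1,3-dithian-2-yl]heptanoate (both C2 epimers) | CCOC(=O)C(CCC[C@@H](C)C1(CC=C(C)C)SCCCS1)P(=O)(OCC)OCC
F7 | step 14 | ethyl (6R)-2-methylidene-6-[2-(3-methylbut-2-en-1-yl)-1,3-dithian-2-yl]heptanoate | CCOC(=O)C(=C)CCC[C@@H](C)C1(CC=C(C)C)SCCCS1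
F8 | step 19 | (2Z,4R,6E)-8-[2-(tert-butyldimethylsilyloxy)-5-methoxy-3-methylphenyl]-4-hydroxy-6-methyl-2-{(4R)-4-[2-(3-methylbut-2-en-1-yl)-1,3-dithian-2-yl]pentyl}octa-2,6-dien-1-yl 2,2-dimethylpropanoate | COc1cc(C)c(O[Si](C)(C)C(C)(C)C)c(C/C=C(\C)C[C@@H](O)/C=C(\COC(=O)C(C)(C)C)CCC[C@@H](C)C2(CC=C(C)C)SCCCS2)c1
F9 | step 19 | (2Z,4R,6E)-8-[2-(tert-butyldimethylsilyloxy)-5-methoxy-3-methylphenyl]-6-methyl-2-{(4R)-4-[2-(3-methylbut-2-en-1-yl)-1,3-dithian-2-yl]pentyl}-4-(triethylsilyloxy)octa-2,6-dien-1-yl 2,2-dimethylpropanoate | COc1cc(C)c(O[Si](C)(C)C(C)(C)C)c(C/C=C(\C)C[C@@H](O[Si](CC)(CC)CC)/C=C(\COC(=O)C(C)(C)C)CCC[C@@H](C)C2(CC=C(C)C)SCCCS2)c1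
F10 | step 19 | (2Z,4R,6E)-8-[2-(tert-butyldimethylsilyloxy)-5-methoxy-3-methylphenyl]-6-methyl-2-{(4R)-4-[2-(3-methylbut-2-en-1-yl)-1,3-dithian-2-yl]pentyl}-4-(triethylsilyloxy)octa-2,6-dien-1-ol | COc1cc(C)c(O[Si](C)(C)C(C)(C)C)c(C/C=C(\C)C[C@@H](O[Si](CC)(CC)CC)/C=C(\CO)CCC[C@@H](C)C2(CC=C(C)C)SCCCS2)c1
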